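**Retrosynthetic overview**
1. Andilesin A (25) ⇐ β‑keto lactone 24 (hydride reduction) ⇐ ring‑A dehydrogenation ⇐ caged silyl enol ether 21.
2. 21 ⇐ intramolecular Diels–Alder reaction of cyclohexa‑2,4‑dienone 20, which closes the cyclopentane and the bicyclo[2.2.2]octane together and sets three stereocentres.
3. 20 ⇐ dearomatising C‑alkylation of phthalide phenol 18 by the triflate of homoallylic alcohol 11.
4. 11 ⇐ formaldehyde ene reaction on cyclohexene lactone 10 ⇐ (R)‑carvone 1; 18 ⇐ Diels–Alder benzannulation of silyloxydiene 14 with bromofuranone 15.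
5. Ring order: ring B (bought), ring‑A lactone, arene (separate branch), cyclopentane plus bicyclooctane (key step), then the ring‑A C=C and the carbinol.

Assumption: one‑ to three‑carbon reagents (MeI, allyl bromide, paraformaldehyde, silylating agents) are treated as reagents and not numbered; C‑7 to C‑12 follow drimane numbering and C‑4/C‑6 of 18 and 20 follow phthalide numbering.

**Step 1**
Reactants: 1 (R)‑(−)‑carvone
Product: 2 (5R)‑5‑(2‑hydroxypropan‑2‑yl)‑2‑methylcyclohex‑2‑en‑1‑one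
Conditions: 50% aq. H2SO4, 0 °C
Reagents that add atoms: water, O
Why: Markovnikov hydration of the isopropenyl group through the tertiary cation leaves the enone and the carvone stereocentre untouched.

**Step 2**
Reactants: 2
Product: 3 (5R,6S)‑5‑(2‑hydroxypropan‑2‑yl)‑2,6‑dimethylcyclohex‑2‑en‑1‑one
Conditions: LiN(i‑Pr)2 (2.2 equiv), THF, −78 °C; MeI
Reagents that add atoms: iodomethane, CI
Why: Kinetic α′‑enolate alkylation (the alkoxide is a spectator); the C‑6 configuration is irrelevant because this centre is re‑enolised in step 3.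

**Step 3**
Reactants: 3
Product: 4 (5R,6S)‑6‑allyl‑5‑(2‑hydroxypropan‑2‑yl)‑2,6‑dimethylcyclohex‑2‑en‑1‑one
Conditions: LiN(i‑Pr)2 (2.2 equiv), THF–DMPU, −78 → 0 °C; allyl bromide
Reagents that add atoms: allyl bromide, C=CCBr
Why: Enolate alkylation anti to the neighbouring C(CH3)2OLi group sets the quaternary centre (drimane C‑10) with allyl trans and methyl cis to that group.

**Step 4**
Reactants: 4
Product: 5 (5R,6S)‑6‑allyl‑5‑(2‑hydroxypropan‑2‑yl)‑2,6‑dimethylcyclohex‑1‑en‑1‑yl trifluoromethanesulfonate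
Conditions: LiBH(s‑Bu)3 (2.2 equiv), THF, −78 °C; then PhNTf2, −78 → 0 °C
Reagents that add atoms: N‑phenylbis(trifluoromethanesulfonimide), O=S(=O)(N(c1ccccc1)S(=O)(=O)C(F)(F)F)C(F)(F)F
Why: Conjugate hydride reduction of the β‑unsubstituted enone gives the tetrasubstituted enolate regiospecifically, and it is trapped on oxygen as the enol triflate.

**Step 5**
Reactants: 5
Product: 6 2‑[(1R,2R)‑2‑allyl‑2,4‑dimethylcyclohex‑3‑en‑1‑yl]propan‑2‑ol
Conditions: Pd(OAc)2 (5 mol%), PPh3, HCO2H, n‑Bu3N, DMF, 60 °C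
Reagents that add atoms: none
Why: Palladium‑catalysed formate hydrogenolysis of the vinyl triflate (Cacchi reduction) leaves the trisubstituted C‑8(Me)=C‑9(H) alkene needed for the ene step.

**Step 6**
Reactants: 6
Product: 7 3‑[(1R,6R)‑6‑(2‑hydroxypropan‑2‑yl)‑1,3‑dimethylcyclohex‑2‑en‑1‑yl]propan‑1‑ol
Conditions: 9‑BBN, THF, 0 °C → rt; then NaOH, H2O2
Reagents that add atoms: hydrogen peroxide, OO
Why: Anti‑Markovnikov hydroboration–oxidation with 9‑BBN, which selects the monosubstituted allyl alkene over the trisubstituted ring alkene.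

**Step 7**
Reactants: 7
Product: 10 (5aR,9aR)‑1,1,5a,7‑tetramethyl‑4,5,5a,8,9,9a‑hexahydro‑2‑benzoxepin‑3(1H)‑one, via hydroxy aldehyde 8 (not isolated), via lactol 9 (not isolated)
Conditions: TEMPO (20 mol%), PhI(OAc)2 (2.5 equiv), CH2Cl2, rt
Reagents that add atoms: none
Why: Oxoammonium oxidation of the primary alcohol, lactol formation with the tertiary alcohol (helped by the gem‑dimethyl group and the trans‑diequatorial arrangement) and a second oxidation give the ε‑lactone (oxidative lactonisation).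

**Step 8**
Reactants: 10
Product: 11 6‑(hydroxymethyl)‑1,1,5a‑trimethyl‑7‑methylideneoctahydro‑2‑benzoxepin‑3(1H)‑one (CH2OH trans to the 5a‑methyl group)
Conditions: (CH2O)n, Me2AlCl (2.5 equiv), CH2Cl2, 0 °C → rt
Reagents that add atoms: formaldehyde (as paraformaldehyde), C=O
Why: Lewis‑acid carbonyl‑ene reaction in which formaldehyde bonds to the less substituted alkene carbon C‑9 on the face opposite the axial angular methyl group, with hydrogen taken from the methyl group cis to the vinylic hydrogen, so the axial 9α‑CH2OH and the exocyclic C‑8 methylene arise together.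

**Step 9**
Reactants: 12 methyl 2‑methyl‑3‑oxopentanoate
Product: 13 methyl 2‑methyl‑3‑[(trimethylsilyl)oxy]pent‑2‑enoate
Conditions: Me3SiCl, Et3N, hexane, rt
Reagents that add atoms: chlorotrimethylsilane, C[Si](C)(C)Cl
Why: O‑silylation of the β‑keto ester enol.

**Step 10**
Reactants: 13
Product: 14 1‑methoxy‑2‑methyl‑1‑[(triisopropylsilyl)oxy]‑3‑[(trimethylsilyl)oxy]penta‑1,3‑diene
Conditions: LiN(i‑Pr)2, THF, −78 °C; i‑Pr3SiOTf
Reagents that add atoms: triisopropylsilyl trifluoromethanesulfonate, CC(C)[Si](C(C)C)(C(C)C)OS(=O)(=O)C(F)(F)F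
Why: γ‑Deprotonation to the extended ester enolate and O‑silylation give a Chan‑type 1‑alkoxy‑1,3‑bis(silyloxy)diene carrying the robust silyl group on the ketene acetal oxygen.

**Step 11**
Reactants: 14; 15 4‑bromofuran‑2(5H)‑one
Product: 18 5‑hydroxy‑4,6‑dimethyl‑7‑[(triisopropylsilyl)oxy]‑2‑benzofuran‑1(3H)‑one, via bromo cycloadduct 16 (not isolated), via aryl trimethylsilyl ether 17 (not isolated)
Conditions: PhMe, 90 °C; then Et3N, rt; 1 M HCl work‑up
Reagents that add atoms: none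
Why: Diels–Alder benzannulation in which the nucleophilic diene terminus bonds to the bromine‑bearing β‑carbon of the butenolide, loss of HBr and MeOH aromatises, and work‑up cleaves only the labile ArO–SiMe3 bond, leaving the C‑5 phenol free and the C‑7 oxygen silylated.

**Step 12**
Reactants: 11; 18
Product: 20 (4R)‑4,6‑dimethyl‑7‑[(triisopropylsilyl)oxy]‑4‑{[(5aR,9aR)‑1,1,5a‑trimethyl‑7‑methylidene‑3‑oxodecahydro‑2‑benzoxepin‑6‑yl]methyl}‑2‑benzofuran‑1,5(3H,4H)‑dione, via triflate 19 (not isolated)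
Conditions: 11, Tf2O, 2,6‑lutidine, CH2Cl2, −78 °C; then 18, LiOt‑Bu, PhMe, 0 → 40 °C
Reagents that add atoms: none
Why: Dearomatising ortho C‑alkylation of the tight lithium phenoxide ion pair in a non‑polar medium by the primary triflate occurs at C‑4 because C‑6 is screened by the OSi(i‑Pr)3 group; the new quaternary centre forms as both epimers (about 1:1, with O‑alkyl ether as by‑product) and is sorted in step 13.

**Step 13**
Reactants: 20
Product: 21 caged silyl enol ether (Diels–Alder adduct with saturated ring‑A lactone; structure in the compound list)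
Conditions: PhMe (0.01 M), BHT, 140 °C, sealed tube
Reagents that add atoms: none
Why: Intramolecular Diels–Alder reaction of the cyclohexa‑2,4‑dienone with the 1,1‑disubstituted alkene, where the axial C‑9 tether lets the diene reach only the α‑face of C‑8 (cis‑fused cyclopentane, C‑7 endo) and so fixes C‑8 and both bridgeheads; only the (4R)‑epimer 20 fits this geometry, its epimer would need a trans‑diaxial bridge and is recovered.

**Step 14**
Reactants: 21
Product: 23 ring‑A enoate of 21 (structure in the compound list), via α‑phenylselanyl lactone 22 (not isolated)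
Conditions: LiN(i‑Pr)2, THF, −78 °C; PhSeBr; then H2O2, pyridine, CH2Cl2, 0 °C → rt
Reagents that add atoms: none
Why: The ε‑lactone α‑CH2 is the only enolisable position (the ketone lies between two quaternary carbons and the butenolide is an enol ether), so selenenylation and selenoxide syn‑elimination give the cis ring enoate.

**Step 15**
Reactants: 23
Product: 25 andilesin A, via β‑keto lactone 24 (not isolated)
Conditions: Bu4NF, AcOH, THF, 0 °C; then NaBH4, MeOH, −40 °C
Reagents that add atoms: none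
Why: Fluoride unmasks the β‑keto lactone, whose epimerisable α‑carbon settles with the lactone carbonyl on the side of the methyl‑bearing ketone bridge, and borohydride then adds to the ketone anti to that α‑substituent (Felkin‑type) to give the cis β‑hydroxy lactone; the hindered cage ketone and the enoate are not reduced.

**Compound list**
1 | (R)‑(−)‑carvone | CC1=CC[C@H](CC1=O)C(C)=C | starting material
2 | (5R)‑5‑(2‑hydroxypropan‑2‑yl)‑2‑methylcyclohex‑2‑en‑1‑one | CC1=CC[C@H](CC1=O)C(C)(C)O | intermediate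
3 | (5R,6S)‑5‑(2‑hydroxypropan‑2‑yl)‑2,6‑dimethylcyclohex‑2‑en‑1‑one (methyl trans to the hydroxypropyl group) | C[C@H]1[C@H](C(C)(C)O)CC=C(C)C1=O | intermediate
4 | (5R,6S)‑6‑allyl‑5‑(2‑hydroxypropan‑2‑yl)‑2,6‑dimethylcyclohex‑2‑en‑1‑one (allyl trans, methyl cis to the hydroxypropyl group) | C=CC[C@@]1(C)[C@H](C(C)(C)O)CC=C(C)C1=O | intermediate
5 | (5R,6S)‑6‑allyl‑5‑(2‑hydroxypropan‑2‑yl)‑2,6‑dimethylcyclohex‑1‑en‑1‑yl trifluoromethanesulfonate | C=CC[C@@]1(C)[C@H](C(C)(C)O)CCC(C)=C1OS(=O)(=O)C(F)(F)F | intermediate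
6 | 2‑[(1R,2R)‑2‑allyl‑2,4‑dimethylcyclohex‑3‑en‑1‑yl]propan‑2‑ol | C=CC[C@@]1(C)[C@H](C(C)(C)O)CCC(C)=C1 | intermediate
7 | 3‑[(1R,6R)‑6‑(2‑hydroxypropan‑2‑yl)‑1,3‑dimethylcyclohex‑2‑en‑1‑yl]propan‑1‑ol | OCCC[C@@]1(C)[C@H](C(C)(C)O)CCC(C)=C1 | intermediate
8 | 3‑[(1R,6R)‑6‑(2‑hydroxypropan‑2‑yl)‑1,3‑dimethylcyclohex‑2‑en‑1‑yl]propanal | O=CCC[C@@]1(C)[C@H](C(C)(C)O)CCC(C)=C1 | intermediate (not isolated)
9 | (5aR,9aR)‑1,1,5a,7‑tetramethyl‑1,3,4,5,5a,8,9,9a‑octahydro‑2‑benzoxepin‑3‑ol (lactol, both anomers) | CC1(C)OC(O)CC[C@@]2(C)[C@H]1CCC(C)=C2 | intermediate (not isolated)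
10 | (5aR,9aR)‑1,1,5a,7‑tetramethyl‑4,5,5a,8,9,9a‑hexahydro‑2‑benzoxepin‑3(1H)‑one | CC1(C)OC(=O)CC[C@@]2(C)[C@H]1CCC(C)=C2 | intermediate
11 | 6‑(hydroxymethyl)‑1,1,5a‑trimethyl‑7‑methylideneoctahydro‑2‑benzoxepin‑3(1H)‑one (CH2OH trans to the 5a‑methyl, cis to H‑9a) | CC1(C)OC(=O)CC[C@@]2(C)[C@H]1CCC(=C)[C@H]2CO | intermediate
12 | methyl 2‑methyl‑3‑oxopentanoate | CCC(=O)C(C)C(=O)OC | starting material
13 | methyl 2‑methyl‑3‑[(trimethylsilyl)oxy]pent‑2‑enoate | CCC(O[Si](C)(C)C)=C(C)C(=O)OC | intermediate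
14 | 1‑methoxy‑2‑methyl‑1‑[(triisopropylsilyl)oxy]‑3‑[(trimethylsilyl)oxy]penta‑1,3‑diene | CC=C(O[Si](C)(C)C)C(C)=C(OC)O[Si](C(C)C)(C(C)C)C(C)C | intermediate
15 | 4‑bromofuran‑2(5H)‑one | O=C1OCC(Br)=C1 | starting material
16 | 3a‑bromo‑7‑methoxy‑4,6‑dimethyl‑7‑[(triisopropylsilyl)oxy]‑5‑[(trimethylsilyl)oxy]‑3a,4,7,7a‑tetrahydro‑2‑benzofuran‑1(3H)‑one | CC1C(O[Si](C)(C)C)=C(C)C(OC)(O[Si](C(C)C)(C(C)C)C(C)C)C2C(=O)OCC12Br | intermediate (not isolated)
17 | 4,6‑dimethyl‑7‑[(triisopropylsilyl)oxy]‑5‑[(trimethylsilyl)oxy]‑2‑benzofuran‑1(3H)‑one | Cc1c(O[Si](C)(C)C)c(C)c(O[Si](C(C)C)(C(C)C)C(C)C)c2C(=O)OCc12 | intermediate (not isolated)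
18 | 5‑hydroxy‑4,6‑dimethyl‑7‑[(triisopropylsilyl)oxy]‑2‑benzofuran‑1(3H)‑one | Cc1c(O)c(C)c(O[Si](C(C)C)(C(C)C)C(C)C)c2C(=O)OCc12 | intermediate
19 | trifluoromethanesulfonate of 11 | CC1(C)OC(=O)CC[C@@]2(C)[C@H]1CCC(=C)[C@H]2COS(=O)(=O)C(F)(F)F | intermediate (not isolated)
20 | (4R)‑C‑alkylated cyclohexa‑2,4‑dienone: dearomatised phthalide with quaternary C‑4 carrying methyl and the CH2 link to drimane C‑9, C‑5 ketone, C‑6=C‑7 silyl enol ether, butenolide | CC1(C)OC(=O)CC[C@@]2(C)[C@H]1CCC(=C)[C@H]2C[C@@]3(C)C(=O)C(C)=C(O[Si](C(C)C)(C(C)C)C(C)C)C4=C3COC4=O | intermediate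
21 | Diels–Alder adduct: 1,2‑dihydro ring‑A lactone, bicyclo[2.2.2]octene with O‑Si(i‑Pr)3 enol ether of the β‑keto lactone | CC1(C)OC(=O)CC[C@@]2(C)[C@H]1CC[C@]13C[C@]4(C)C(=O)[C@](C)(C[C@@H]21)[C@]31COC(=O)C1=C4O[Si](C(C)C)(C(C)C)C(C)C | intermediate
22 | α‑phenylselanyl ε‑lactone of 21 (selenide epimers) | CC1(C)OC(=O)C([Se]c5ccccc5)C[C@@]2(C)[C@H]1CC[C@]13C[C@]4(C)C(=O)[C@](C)(C[C@@H]21)[C@]31COC(=O)C1=C4O[Si](C(C)C)(C(C)C)C(C)C | intermediate (not isolated)
23 | ring‑A enoate, O‑Si(i‑Pr)3 enol ether of dehydroandilesin A | CC1(C)OC(=O)C=C[C@@]2(C)[C@H]1CC[C@]13C[C@]4(C)C(=O)[C@](C)(C[C@@H]21)[C@]31COC(=O)C1=C4O[Si](C(C)C)(C(C)C)C(C)C | intermediate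
24 | β‑keto lactone (carbinol of 25 oxidised to ketone; keto tautomer shown) | CC1(C)OC(=O)C=C[C@@]2(C)[C@H]1CC[C@]13C[C@]4(C)C(=O)[C@](C)(C[C@@H]21)[C@]31COC(=O)[C@H]1C4=O | intermediate (not isolated)
25 | andilesin A | CC1(C)OC(=O)C=C[C@@]2(C)[C@H]1CC[C@]13C[C@]4(C)C(=O)[C@](C)(C[C@@H]21)[C@]31COC(=O)[C@H]1[C@H]4O | target

**Step count:** 15 steps in total; longest linear sequence 12 steps (steps 1–8 and 12–15); steps 9–11 form the second branch.

**Three steps most likely to fail**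

Step 12 (C‑ versus O‑alkylation of the phenoxide by an unactivated, hindered primary electrophile; no control of the new C‑4 centre). The fallback sets out from 11 and comes back at 20. Alcohol 11 is converted with PhSSPh and n‑Bu3P into the phenyl sulfide F1. SO2Cl2 at −78 °C gives the S‑chlorosulfonium chloride F2, which is treated with phenol 18 and then Et3N. The aryloxysulfonium ylide F3 undergoes a [2,3]‑sigmatropic shift that delivers the carbon to C‑4 intramolecularly (C‑6 is again screened), giving the α‑phenylthio dienone F4. Raney Ni (deactivated with acetone, 0 °C) removes sulfur and gives 20.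

Step 13 (only the (4R)‑epimer can cyclise, and the new bond joins two quaternary carbons). The fallback sets out from the step‑12 mixture and comes back at 20. The recovered (4S)‑epimer F5 is irradiated (365 nm, benzene, 20 °C). 6π‑Electrocyclic ring opening gives the dienylketene F6, which recloses in the dark to a 1:1 mixture of 20 and F5; this mixture is returned to step 13.

Step 15 (facial selectivity at the carbinol carbon). The fallback sets out from 24 and comes back at 25. If NaBH4 gives mainly the epimeric carbinol F7, it is equilibrated through 24 with Al(Oi‑Pr)3 in i‑PrOH containing a little acetone (Meerwein–Ponndorf–Verley/Oppenauer conditions). This leads to the thermodynamically preferred cis β‑hydroxy lactone 25, whose hydroxyl is hydrogen‑bonded to the lactone carbonyl and faces the flat ketone bridge.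

**Further compounds**
F1 | step 12 | phenyl sulfide from 11 | CC1(C)OC(=O)CC[C@@]2(C)[C@H]1CCC(=C)[C@H]2CSc3ccccc3
F2 | step 12 | S‑chlorosulfonium chloride of F1 | CC1(C)OC(=O)CC[C@@]2(C)[C@H]1CCC(=C)[C@H]2C[S+](Cl)c3ccccc3.[Cl-]
F3 | step 12 | aryloxysulfonium ylide | CC1(C)OC(=O)CC[C@@]2(C)[C@H]1CCC(=C)[C@H]2[CH-][S+](c3ccccc3)Oc4c(C)c5COC(=O)c5c(O[Si](C(C)C)(C(C)C)C(C)C)c4C
F4 | step 12 | α‑phenylthio dienone | CC1(C)OC(=O)CC[C@@]2(C)[C@H]1CCC(=C)[C@H]2C(Sc3ccccc3)C4(C)C(=O)C(C)=C(O[Si](C(C)C)(C(C)C)C(C)C)C5=C4COC5=O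
F5 | step 13 | (4S)‑epimer of 20 | CC1(C)OC(=O)CC[C@@]2(C)[C@H]1CCC(=C)[C@H]2C[C@]3(C)C(=O)C(C)=C(O[Si](C(C)C)(C(C)C)C(C)C)C4=C3COC4=O
F6 | step 13 | dienylketene from ring opening of F5 | CC1(C)OC(=O)CC[C@@]2(C)[C@H]1CCC(=C)[C@H]2CC(C)=C3COC(=O)C3=C(O[Si](C(C)C)(C(C)C)C(C)C)C(C)=C=O
F7 | step 15 | carbinol epimer of andilesin A | CC1(C)OC(=O)C=C[C@@]2(C)[C@H]1CC[C@]13C[C@]4(C)C(=O)[C@](C)(C[C@@H]21)[C@]31COC(=O)[C@H]1[C@@H]4O
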